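In Sunday's run Z grows at 0.676 of its early speed after 20.0 min, taking the gain per minute from there to 50.0 min over the gain per minute before. The flask asked about is that same flask, followed on.

common to all: J 0.054 M; X 0.054 M; G 54 µM

| flask | E | remark |
|---|---|---|
| Sunday's | 0.054 M | the very flask that is asked about, followed so far |
| flask | 0.0540 M |  |

Sunday's run (percent of the J and X together charged)

| time / min | Z / % |
|---|---|
| 10.0 | 2.9 |
| 20.0 | 6.8 |
| 25.0 | 8.4 |
| 40.0 | 11.2 |
| 50.0 | 13.7 |

(scatter of a reading: 0.5 percentage points)

* apparent order in G when 20 % of the J and X together are converted (percent change of the rate of making Z for one percent more G charged)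

- G is single-handed; J and X are mirror images of each other, charged as a racemate, each of them at the stated concentration
- given per volume of solution although it is solid: E
- the numbers in the tables scatter with a standard deviation of 0.5 percentage points
- at the start none of E is in solution
- no earlier run changes the charge of G; that part of a forecast is a guess

Does falling c(J) account for this? Z comes from J, and the average c(J) of the later stretch is 0.853 of the earlier one, which is a smaller drop. So the speed per unit of J still falls, to 0.793.

The centres of the two stretches lie 25.0 min apart, which makes the fading 0.557 h⁻¹. No run varies G, so it is my assumption that this fading is G going out of work (catalyst deactivation).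

What does that do to the order? At 0.834 h, the moment asked about, ln(c(G) charged / c(G) working) is 0.464; I call this the loss exponent. One percent more G reaches the same conversion about one percent sooner, so G has faded less, and I reckon the order as one plus the exponent: 1.46, a reading that carries the scatter of 0.5 percentage points.

The forecast says 0.7, expecting “mixed control leaning towards catalysis”; my reading differs from it.

The flask gives 1.2, lower than my 1.46.

    D + G → L (k = 0.00950 M⁻¹ s⁻¹)
    E ⇌ D, rate k2*(cs2 - [D]) while solid is left; crystals form when [D] > cs2 (solubility = 8.70 mM, k = 0.0250 s⁻¹)
    D + G + J → G + Z (k = 270 M⁻² s⁻¹)
    D + G + X → G + Q (k = 110 M⁻² s⁻¹)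

At 0.500 h G stands at 86.9 % and L at 13.1 % of the catalyst charged. My loss exponent of 0.464 came from the scattered Z readings; carrying G's simulated decline on at the same pace to 0.834 h gives an exponent of 0.234. Now take a second flask with twice the G. With this exponent, the average on the way to that conversion goes from 0.117 to 0.0585, so the time should shrink by a factor 0.472. The simulated factor is 0.494.

The runs stem from a simulated flask for an exercise; noise was put on by code.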